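All constants are those of an exercise; the flask was simulated.

The time of reading came first: 20 h in the grey and teal flasks, an average 20 h in the red tank, an average 100 h in the green tank, and the next run would go to whichever set-up gave the most target.

    starting material + free catalyst → catalyst intermediate (k1 = 26 /M/h)
    precatalyst ⇌ free catalyst (K2 = 0.52, k2 = 0.026 /h)
    catalyst intermediate → free catalyst + target (k3 = 2.8 /h)
    2 starting material → self-condensation product (k4 = 0.52 /M/h)

the same everywhere: precatalyst 5 mol%

|  | starting material | remark | time |
|---|---|---|---|
| red | 0.050 M | a single well-mixed tank run continuously and read at steady state, 20 h in it on average |  |
| grey | 0.050 M (fed, over 16.0 h) | a stirred flask in which starting material is dosed at a steady rate over 16.0 h without added volume, worked up at 20 h | 20 h |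
| teal | 0.050 M | a closed flask charged with all of it at once and left for 20 h | 20 h |
| green | 0.050 M | a single well-mixed tank run continuously and read at steady state, 100 h in it on average |  |

- percentages count the starting material that a species holds: one self-condensation product counts as two
- a doubled species enters its step squared and goes two at a time
- the stated concentrations are those of everything mixed, before any reaction; amounts are the same in each set-up
- the feed brings no volume worth counting
- run time (grey): 20 h

- the set-up with the highest amount of target at the outlet or at the end, in percent of the starting material put in ("none" if the first two lie within 2 percentage points) (red / grey / teal / green / none)
- amount of target at the outlet or at the end, in percent of the starting material put in, red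
- amount of target at the outlet or at the end, in percent of the starting material put in, grey
- amount of target at the outlet or at the end, in percent of the starting material put in, teal
- amount of target at the outlet or at the end, in percent of the starting material put in, green

I compared the two ways out of starting material at one moment. The catalytic route takes it at its rate constant times free catalyst times starting material, and self-condensation takes it at double its rate constant times starting material squared. I put free catalyst at its equilibrium level, 34.2 % of the 0.00250 M charged as precatalyst, which is 8.55 × 10⁻⁴ M. That gave 0.0214 M, which I named the crossover concentration, the level of starting material at which the two routes consume it equally. The catalytic share, the selectivity, is then crossover over crossover plus the level.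

The charge of 0.050 M is 2.34 times the crossover. Free catalyst also starts from nothing and relaxes, by its exchange with precatalyst alone, with a half-life of 9.12 h, so the teal flask begins on the self-condensation side and the comparison improves with time.

My decision therefore turned on which vessel could hold starting material under crossover. At crossover the two routes together consume 9.51 × 10⁻⁴ M/h. The grey flask is fed faster, at 0.00313 M/h. The red tank would have to consume 0.00143 M/h to sit there, also more. The green tank needs less, 2.86 × 10⁻⁴ M/h. So I chose green. With free catalyst still taken at its equilibrium level, the balance of the green tank gave me an estimate of 0.0114 M of starting material and 50.5 % of target. I took the reckoning no further for the other set-ups.

The forecast gave 12.7 % for red, 9.9 % for grey, 10.4 % for teal and 45.4 % for green, lower than my green figure, and named green best: “its long residence time gives the catalyst time to activate and holds starting material low”.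

The simulation gave 12.7 % for red, 9.92 % for grey, 10.2 % for teal and 45.2 % for green, so green was best.

The green tank won because of back-mixing and the longer stay: without them its target falls from 45.2 % to 10.2 %. Its level stood at 0.0121 M, under crossover. The teal flask read at 3.0 d is the second case. At 20 h it held 0.0211 M, about crossover, and it later fell to 8.44 % of its charge. Summing the crossover share over that fall adds 22 percentage points to 10.2 %, giving 31.9 %; the computed result is 30.9 %.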